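**Retrosynthetic overview**

1. Ring numbering used throughout: C1 (CH–O-angelate), C2 (CH2), C3/C4 (oxirane, methyl on C3), C5 (CH–OAc), C6 (CH–iPr), C7, C8, C9/C10 (oxirane, methyl on C9). The strategy rests on the two 2,3-epoxy alcohol arrays of like relative configuration in the ten-membered carbocycle, O–C1/C10(–O–)C9 and O–C5/C4(–O–)C3.
2. The C1 angelate and C5 acetate come off to give diepoxy diol 24. Its two trans, trisubstituted oxiranes (C9–O–C10 and C3–O–C4) are then traced in one operation to the bis(cis-epoxide) diol 22 by a twofold Payne rearrangement.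
3. 22 comes from two hydroxyl-directed epoxidations, C4=C5 on the open chain and C10=C1 in the ring, placed either side of a ring-closing metathesis at C10=C1.
4. The open chain comes from a (Z)-selective Wittig union at C4=C5 of phosphonium salt 10 (C5–C10) with aldehyde 15 (C1–C4). C6 and C9 are taken from (1S,4R)-p-mentha-2,8-dien-1-ol by ozonolytic opening of its ring, and C3 from (R)-2-methylglycidol, so no ketone addition has to be made enantioselective.
5. Order of ring formation: C4–C5 cis-oxirane (step 12), ten-membered carbocycle (step 14), C10–C1 cis-oxirane (step 15), then both final oxiranes at once (step 16).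

Key step: step 16

Assumption: (1S,4R)-p-mentha-2,8-dien-1-ol (the (R)-limonene-derived alcohol with methyl and isopropenyl trans), (R)-2-methylglycidol and angelic acid are taken as purchasable; stereodescriptors given for ring compounds follow the ring numbering above.

**Route**

Step 1
Reactants: 1 (1S,4R)-p-mentha-2,8-dien-1-ol
Product: 2 (1S,4S)-p-menth-2-en-1-ol
Conditions: H2 (1 atm), RhCl(PPh3)3 (3 mol%), benzene/EtOH 1:1, 20 °C, stopped after one equivalent of H2
Reagents that add atoms: none
Why: Chemoselective homogeneous hydrogenation, in which RhCl(PPh3)3 discriminates alkenes by steric access, should saturate the exposed 1,1-disubstituted isopropenyl group well before the ring alkene flanked by the quaternary carbinol carbon and the branched C4; no stereocentre is formed (the C4 descriptor changes from R to S only by a priority change).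

Step 2
Reactants: 2 (1S,4S)-p-menth-2-en-1-ol
Product: 5 (2S,5S)-6-hydroxy-2-methyl-5-(propan-2-yl)oxane-2-carbaldehyde (lactol; anomer mixture), via ozonide 3 (not isolated), via hydroxy dialdehyde 4 (not isolated)
Conditions: O3, CH2Cl2, −78 °C; then Me2S, −78 → 20 °C
Reagents that add atoms: ozone, [O-][O+]=O
Why: Ozonolysis with reductive work-up cleaves the single alkene into the C10 and C5 aldehydes of the future ring, and the tertiary hydroxyl, which can reach only C5 through a six-membered ring, closes a lactol there and so tells the two carbonyl ends apart without touching either stereocentre.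

Step 3
Reactants: 5 lactol aldehyde
Product: 6 (3S,6S)-6-ethenyl-6-methyl-3-(propan-2-yl)oxan-2-ol (anomer mixture)
Conditions: Ph3PCH3Br (2.2 equiv), KN(SiMe3)2 (2.1 equiv), THF, 0 °C; then 5, −78 → −20 °C
Reagents that add atoms: methyltriphenylphosphonium bromide, C[P+](c1ccccc1)(c1ccccc1)c1ccccc1.[Br-]
Why: Wittig methylenation of the free, non-enolisable C10 aldehyde, the first equivalent of ylide turning the lactol into its alkoxide, which stays closed at low temperature and keeps C5 masked.

Step 4
Reactants: 6 vinyl lactol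
Product: 7 (2S,5S)-5-methyl-2-(propan-2-yl)hept-6-ene-1,5-diol
Conditions: NaBH4, MeOH, 0 → 20 °C
Reagents that add atoms: none
Why: Borohydride reduction of the lactol through its open hydroxy aldehyde form gives the primary C5 alcohol and frees the tertiary C9 hydroxyl, no stereocentre being involved.

Step 5
Reactants: 7 ene diol
Product: 8 (3S,6S)-7-iodo-3-methyl-6-(propan-2-yl)hept-1-en-3-ol
Conditions: PPh3, I2, imidazole, CH2Cl2, 0 °C
Reagents that add atoms: iodine, II
Why: Appel iodination, in which only the primary alcohol forms an alkoxyphosphonium ion that iodide can displace, the tertiary allylic hydroxyl being too hindered to react at 0 °C.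

Step 6
Reactants: 8 iodo alcohol
Product: 9 triethyl{[(3S,6S)-7-iodo-3-methyl-6-(propan-2-yl)hept-1-en-3-yl]oxy}silane
Conditions: Et3SiOTf, 2,6-lutidine, CH2Cl2, −78 → 0 °C
Reagents that add atoms: triethylsilyl trifluoromethanesulfonate, CC[Si](CC)(CC)OS(=O)(=O)C(F)(F)F
Why: Silylation of the tertiary alcohol with a silyl triflate and a hindered base, which blocks intramolecular O-alkylation by the iodide and keeps the C9 oxygen masked until the first epoxidation is done.

Step 7
Reactants: 9 silyl ether iodide
Product: 10 [(2S,5S)-5-methyl-2-(propan-2-yl)-5-(triethylsilyloxy)hept-6-en-1-yl]triphenylphosphonium iodide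
Conditions: PPh3, iPr2NEt (0.1 equiv), MeCN, 80 °C
Reagents that add atoms: triphenylphosphine, c1ccc(cc1)P(c1ccccc1)c1ccccc1
Why: SN2 quaternisation of triphenylphosphine by the primary iodide gives the Wittig salt, the β-branch at C6 only slowing the reaction.

Step 8
Reactants: 11 (R)-2-methylglycidol [(R)-(2-methyloxiran-2-yl)methanol]; 12 vinylmagnesium bromide
Product: 13 (S)-2-methylpent-4-ene-1,2-diol
Conditions: 12 (3 equiv), CuI (10 mol%), THF, −30 → 0 °C
Reagents that add atoms: vinylmagnesium bromide (12), C=C[Mg]Br
Why: Copper-catalysed Grignard opening of the 2,2-disubstituted epoxide at its CH2 terminus (SN2) installs the allyl group C2–C1 and leaves the quaternary stereocentre, the future C3, untouched (its descriptor becomes S by a priority change).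

Step 9
Reactants: 13 (S)-2-methylpent-4-ene-1,2-diol
Product: 14 (S)-2-methyl-1,2-bis(trimethylsilyloxy)pent-4-ene
Conditions: Me3SiCl, imidazole, DMF, 0 → 20 °C
Reagents that add atoms: chlorotrimethylsilane, C[Si](C)(C)Cl
Why: Exhaustive silylation covers the primary and the tertiary hydroxyl with a group that can later be removed in the presence of the triethylsilyl ether at C9.

Step 10
Reactants: 14 bis(trimethylsilyl) ether
Product: 15 (S)-2-methyl-2-(trimethylsilyloxy)pent-4-enal
Conditions: (COCl)2, DMSO, CH2Cl2, −78 → −35 °C; then Et3N, −78 → 0 °C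
Reagents that add atoms: none
Why: Swern oxidation acting directly on the primary trimethylsilyl ether, which the chlorosulfonium salt cleaves and oxidises to the aldehyde while the tertiary silyl ether is inert; the aldehyde has no α-hydrogen and cannot epimerise.

Step 11
Reactants: 10 phosphonium iodide; 15 α-silyloxy aldehyde
Product: 18 (4S,5Z,7S,10S)-4,10-dimethyl-7-(propan-2-yl)-10-(triethylsilyloxy)dodeca-1,5,11-trien-4-ol, via ylide 16 (not isolated), via bis-silyl triene 17 (not isolated)
Conditions: 10, NaN(SiMe3)2, THF, −78 → 0 °C; then 15, −78 → 20 °C; then K2CO3, MeOH, 20 °C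
Reagents that add atoms: none
Why: Lithium-free Wittig olefination of a non-stabilised ylide, whose kinetically controlled oxaphosphetane formation gives the (Z)-alkene C4=C5, followed in the same flask by methanolysis of the labile tertiary trimethylsilyl ether only.

Step 12
Reactants: 18 triene with free C3–OH
Product: 19 (2S)-2-{(2R,3R)-3-[(3S,6S)-2,6-dimethyl-6-(triethylsilyloxy)oct-7-en-3-yl]oxiran-2-yl}pent-4-en-2-ol
Conditions: VO(acac)2 (5 mol%), t-BuOOH (1.3 equiv, decane), CH2Cl2, 0 °C
Reagents that add atoms: tert-butyl hydroperoxide, CC(C)(C)OO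
Why: Hydroxyl-directed epoxidation of the only alkene that is allylic to a free hydroxyl, stereospecific for the cis-oxirane and delivered from the face of the C3–OH that lies anti to the isopropyl group when C6–H eclipses the alkene (allylic 1,3-strain), which sets C4 and C5 as R,R; doing this before ring closure also removes the internal alkene that would divert the metathesis catalyst from C10 to C5 and give a cyclohexene.

Step 13
Reactants: 19 silyl-protected epoxy alcohol
Product: 20 (3S,6S)-6-{(2R,3R)-3-[(2S)-2-hydroxypent-4-en-2-yl]oxiran-2-yl}-3,7-dimethyloct-1-en-3-ol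
Conditions: Bu4NF, AcOH (1:1), THF, 0 → 20 °C
Reagents that add atoms: none
Why: Fluoride-mediated desilylation of the tertiary triethylsilyl ether, buffered with acetic acid so that the epoxy alcohol neither rearranges nor cyclises under basic conditions.

Step 14
Reactants: 20 epoxy diene diol
Product: 21 (1R,2S,4Z,6S,9S,10R)-2,6-dimethyl-9-(propan-2-yl)-11-oxabicyclo[8.1.0]undec-4-ene-2,6-diol
Conditions: second-generation Hoveyda–Grubbs catalyst RuCl2(H2IMes)(=CH-C6H4-2-OiPr) (10 mol%), 1,4-benzoquinone (20 mol%), toluene (1 mM), 80 °C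
Reagents that add atoms: none
Why: Ring-closing metathesis of the two terminal alkenes with loss of ethene, helped by the free tertiary allylic hydroxyl at the hindered vinyl end and by the fold that the quaternary C3 and C9 and the cis-oxirane impose on the chain; ring strain should make the (Z)-alkene C10=C1 the product in a ten-membered ring.

Step 15
Reactants: 21 macrocyclic epoxy ene diol
Product: 22 (1R,3S,4R,5R,6S,9S,10R)-1,10:4,5-diepoxy-3,9-dimethyl-6-(propan-2-yl)cyclodecane-3,9-diol
Conditions: VO(acac)2 (5 mol%), t-BuOOH (1.5 equiv, decane), CH2Cl2, 0 → 20 °C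
Reagents that add atoms: tert-butyl hydroperoxide, CC(C)(C)OO
Why: Hydroxyl-directed epoxidation of the (Z)-allylic tertiary alcohol, in which allylic 1,3-strain against C2 keeps the C9 methyl out of the alkene plane so that the C9–OH sits on the outer face of the ring alkene and delivers oxygen there, cis to both hydroxyls, setting C10 and C1 as R,R.

Step 16
Reactants: 22 bis(cis-epoxide) diol
Product: 24 (1R,3S,4S,5R,6S,9S,10S)-3,4:9,10-diepoxy-3,9-dimethyl-6-(propan-2-yl)cyclodecane-1,5-diol, via half-rearranged diepoxy diol 23 (not isolated)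
Conditions: 0.5 M aq NaOH, t-BuOH, 20 → 40 °C
Reagents that add atoms: none
Why: Hydroxide reversibly deprotonates the tertiary alcohols at C9 and C3, and each alkoxide attacks the neighbouring oxirane carbon (C10, C4) from the side opposite the departing oxygen, so the C10–O and C4–O bonds of the cis-oxiranes break, the C9–O–C10 and C3–O–C4 oxiranes form and the oxygens left on C1 and C5 become secondary alkoxides, the half-rearranged compound 23 being passed through. This is the Payne rearrangement of 2,3-epoxy alcohols in aqueous base, run here twice in one molecule. Each oxirane closes in the 3-exo-tet mode. C10 and C4 are inverted (R to S) by the backside displacement, so their configuration is dictated by the cis-oxiranes and by C9 and C3, while C1, C3, C5 and C9 keep their C–O bonds and their configuration. The step needs the equilibrium on the product side and no ether formation across the ring: the first should hold because each half trades a disubstituted cis-oxirane and a tertiary alkoxide for a trisubstituted trans-oxirane and a less basic, better solvated secondary alkoxide. The second should hold because the competing attacks (C9–O on C5 across the ring in a six-membered mode, C1–O on C3 or C4 in four-membered or endo five-membered modes, C5–O on the tertiary C9) are far slower than a 3-exo closure on the adjacent carbon.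

Step 17
Reactants: 24 diepoxy diol; 25 angelic acid [(Z)-2-methylbut-2-enoic acid]
Product: 27 C1 angelate of 24 (C5–OH free), via mixed anhydride 26 (not isolated)
Conditions: 25, 2,4,6-trichlorobenzoyl chloride, Et3N, toluene, 20 °C, filtered; then 24, toluene, 70 °C
Reagents that add atoms: angelic acid (25), C/C=C(/C)C(=O)O
Why: Yamaguchi esterification through the preformed mixed anhydride and without a nucleophilic catalyst, conditions that transfer the angeloyl group without Z-to-E isomerisation, the bulky anhydride acylating the C1 hydroxyl next to CH2 in preference to the C5 hydroxyl next to the isopropyl-bearing C6.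

Step 18
Reactants: 27 C1 angelate
Product: 28 target, (1R,3S,4S,5R,6S,9S,10S)-5-acetoxy-3,4:9,10-diepoxy-3,9-dimethyl-6-(propan-2-yl)cyclodecan-1-yl (Z)-2-methylbut-2-enoate
Conditions: Ac2O, pyridine, DMAP (5 mol%), CH2Cl2, 0 → 20 °C
Reagents that add atoms: acetic anhydride, CC(=O)OC(C)=O
Why: Base-catalysed acetylation of the remaining hindered secondary alcohol under mild conditions that the angelate and both trisubstituted oxiranes tolerate.

**Compound list**

1 | (1S,4R)-p-mentha-2,8-dien-1-ol | C[C@@]1(O)C=C[C@H](C(C)=C)CC1 | starting material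
2 | (1S,4S)-p-menth-2-en-1-ol | C[C@@]1(O)C=C[C@H](C(C)C)CC1 | intermediate
3 | secondary ozonide of 2, 2-methyl-5-(propan-2-yl)-7,8,9-trioxabicyclo[4.2.1]nonan-2-ol (2S,5S; bridgeheads as formed) | C[C@]1(O)CC[C@@H](C(C)C)C2OOC1O2 | intermediate (not isolated)
4 | (2S,5S)-2-hydroxy-2-methyl-5-(propan-2-yl)hexanedial | O=C[C@@](C)(O)CC[C@@H](C(C)C)C=O | intermediate (not isolated)
5 | (2S,5S)-6-hydroxy-2-methyl-5-(propan-2-yl)oxane-2-carbaldehyde, anomer mixture | O=C[C@]1(C)CC[C@@H](C(C)C)C(O)O1 | intermediate
6 | (3S,6S)-6-ethenyl-6-methyl-3-(propan-2-yl)oxan-2-ol, anomer mixture | C=C[C@]1(C)CC[C@@H](C(C)C)C(O)O1 | intermediate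
7 | (2S,5S)-5-methyl-2-(propan-2-yl)hept-6-ene-1,5-diol | C=C[C@@](C)(O)CC[C@@H](C(C)C)CO | intermediate
8 | (3S,6S)-7-iodo-3-methyl-6-(propan-2-yl)hept-1-en-3-ol | C=C[C@@](C)(O)CC[C@@H](C(C)C)CI | intermediate
9 | triethyl{[(3S,6S)-7-iodo-3-methyl-6-(propan-2-yl)hept-1-en-3-yl]oxy}silane | C=C[C@@](C)(O[Si](CC)(CC)CC)CC[C@@H](C(C)C)CI | intermediate
10 | [(2S,5S)-5-methyl-2-(propan-2-yl)-5-(triethylsilyloxy)hept-6-en-1-yl]triphenylphosphonium iodide | C=C[C@@](C)(O[Si](CC)(CC)CC)CC[C@@H](C(C)C)C[P+](c1ccccc1)(c1ccccc1)c1ccccc1.[I-] | intermediate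
11 | (R)-2-methylglycidol | C[C@@]1(CO)CO1 | starting material
12 | vinylmagnesium bromide | C=C[Mg]Br | starting material
13 | (S)-2-methylpent-4-ene-1,2-diol | C=CC[C@](C)(O)CO | intermediate
14 | (S)-2-methyl-1,2-bis(trimethylsilyloxy)pent-4-ene | C=CC[C@](C)(O[Si](C)(C)C)CO[Si](C)(C)C | intermediate
15 | (S)-2-methyl-2-(trimethylsilyloxy)pent-4-enal | C=CC[C@](C)(O[Si](C)(C)C)C=O | intermediate
16 | ylide of 10, [(2S,5S)-5-methyl-2-(propan-2-yl)-5-(triethylsilyloxy)hept-6-en-1-ylidene]triphenylphosphorane | C=C[C@@](C)(O[Si](CC)(CC)CC)CC[C@@H](C(C)C)C=P(c1ccccc1)(c1ccccc1)c1ccccc1 | intermediate (not isolated)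
17 | (3S,6S,7Z,9S)-3,9-dimethyl-6-(propan-2-yl)-3-(triethylsilyloxy)-9-(trimethylsilyloxy)dodeca-1,7,11-triene | C=C[C@@](C)(O[Si](CC)(CC)CC)CC[C@@H](C(C)C)/C=C\[C@@](C)(O[Si](C)(C)C)CC=C | intermediate (not isolated)
18 | (4S,5Z,7S,10S)-4,10-dimethyl-7-(propan-2-yl)-10-(triethylsilyloxy)dodeca-1,5,11-trien-4-ol | C=C[C@@](C)(O[Si](CC)(CC)CC)CC[C@@H](C(C)C)/C=C\[C@@](C)(O)CC=C | intermediate
19 | (2S)-2-{(2R,3R)-3-[(3S,6S)-2,6-dimethyl-6-(triethylsilyloxy)oct-7-en-3-yl]oxiran-2-yl}pent-4-en-2-ol | C=C[C@@](C)(O[Si](CC)(CC)CC)CC[C@@H](C(C)C)[C@H]1O[C@H]1[C@@](C)(O)CC=C | intermediate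
20 | (3S,6S)-6-{(2R,3R)-3-[(2S)-2-hydroxypent-4-en-2-yl]oxiran-2-yl}-3,7-dimethyloct-1-en-3-ol | C=C[C@@](C)(O)CC[C@@H](C(C)C)[C@H]1O[C@H]1[C@@](C)(O)CC=C | intermediate
21 | (1R,2S,4Z,6S,9S,10R)-2,6-dimethyl-9-(propan-2-yl)-11-oxabicyclo[8.1.0]undec-4-ene-2,6-diol (ring numbering: C10=C1 Z, cis-oxirane C4–C5, carbinols C3 and C9) | C1/C=C\[C@@](C)(O)CC[C@@H](C(C)C)[C@H]2O[C@H]2[C@@]1(C)O | intermediate
22 | (1R,3S,4R,5R,6S,9S,10R)-1,10:4,5-diepoxy-3,9-dimethyl-6-(propan-2-yl)cyclodecane-3,9-diol (bis(cis-epoxide) diol) | O1[C@@H]2C[C@](C)(O)[C@@H]3O[C@@H]3[C@H](C(C)C)CC[C@](C)(O)[C@H]12 | intermediate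
23 | (1R,3S,4R,5R,6S,9S,10S)-4,5:9,10-diepoxy-3,9-dimethyl-6-(propan-2-yl)cyclodecane-1,3-diol | O[C@@H]1C[C@](C)(O)[C@@H]3O[C@@H]3[C@H](C(C)C)CC[C@]2(C)O[C@@H]12 | intermediate (not isolated)
24 | (1R,3S,4S,5R,6S,9S,10S)-3,4:9,10-diepoxy-3,9-dimethyl-6-(propan-2-yl)cyclodecane-1,5-diol | O[C@@H]1C[C@]2(C)O[C@H]2[C@H](O)[C@H](C(C)C)CC[C@]2(C)O[C@@H]12 | intermediate
25 | angelic acid, (Z)-2-methylbut-2-enoic acid | C/C=C(/C)C(=O)O | starting material
26 | (Z)-2-methylbut-2-enoic 2,4,6-trichlorobenzoic anhydride | C/C=C(/C)C(=O)OC(=O)c1c(Cl)cc(Cl)cc1Cl | intermediate (not isolated)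
27 | (1R,3S,4S,5R,6S,9S,10S)-3,4:9,10-diepoxy-5-hydroxy-3,9-dimethyl-6-(propan-2-yl)cyclodecan-1-yl (Z)-2-methylbut-2-enoate | C/C=C(/C)C(=O)O[C@@H]1C[C@]2(C)O[C@H]2[C@H](O)[C@H](C(C)C)CC[C@]2(C)O[C@@H]12 | intermediate
28 | (1R,3S,4S,5R,6S,9S,10S)-5-acetoxy-3,4:9,10-diepoxy-3,9-dimethyl-6-(propan-2-yl)cyclodecan-1-yl (Z)-2-methylbut-2-enoate | C/C=C(/C)C(=O)O[C@@H]1C[C@]2(C)O[C@H]2[C@H](OC(C)=O)[C@H](C(C)C)CC[C@]2(C)O[C@@H]12 | target

**Step count**

Total: 18 steps. Longest linear sequence: 15 steps (steps 1–7 and 11–18, from 1 to 28); the side branch is steps 8–10.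

**Steps most likely to fail, with fallbacks**

Step 16, twofold Payne rearrangement. The equilibrium may stop at the half-rearranged stage, the C9 alkoxide may open the C4–C5 oxirane at C5 across the ring (irreversible six-membered ether formation), or hydroxide may open an oxirane. The fallback sets out from 22 and comes back at 24. The rearrangement is run water-free under kinetic trapping: NaH in THF/DMF at 0 °C forms the alkoxides, and tert-butyldimethylsilyl chloride present in the flask silylates the secondary alkoxides released at C1 and C5 far faster than the hindered tertiary ones. This pulls both halves through to the 1,5-bis(tert-butyldimethylsilyl) ether of 24, F1; Bu4NF in THF then gives 24.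

Step 14, ring-closing metathesis. Cross-metathesis to dimers and oligomers may outrun closure of the strained ten-membered ring, or the hindered vinyl carbinol end may not be engaged. The fallback sets out from 20 and comes back at 21. The two tertiary hydroxyls are first tied together with iPr2Si(OTf)2 and 2,6-lutidine at high dilution to give the cyclic diisopropylsilylene of 20, F2. Metathesis then has to close only an eight-membered ring (Si, O, C9, C10, C1, C2, C3, O) inside a preformed, flexible silicon-containing ring, giving the bridged diisopropylsilylene of 21, F3. Bu4NF/AcOH removes the tether and delivers 21.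

Step 12, first directed epoxidation. Facial selectivity may be poor, because methyl and allyl on C3 differ little in size and the bias rests on the isopropyl group at C6. The fallback sets out from 18 and comes back at 19. Substrate control is replaced by catalyst control: Hf(OtBu)4 with a chiral C2-symmetric bis(hydroxamic acid) ligand and cumene hydroperoxide, a system made for tertiary allylic alcohols, with the ligand enantiomer chosen to deliver oxygen to the required face. The product is 19 itself, so no new compound is made (F0).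

**Further compounds**

F1 | step 16 | (1R,3S,4S,5R,6S,9S,10S)-1,5-bis(tert-butyldimethylsilyloxy)-3,4:9,10-diepoxy-3,9-dimethyl-6-(propan-2-yl)cyclodecane | CC(C)(C)[Si](C)(C)O[C@@H]1C[C@]2(C)O[C@H]2[C@H](O[Si](C)(C)C(C)(C)C)[C@H](C(C)C)CC[C@]2(C)O[C@@H]12
F2 | step 14 | cyclic diisopropylsilylene of 20 (silicon bridging O3 and O9) | C=C[C@]1(C)CC[C@@H](C(C)C)[C@H]2O[C@H]2[C@](C)(CC=C)O[Si](C(C)C)(C(C)C)O1
F3 | step 14 | cyclic diisopropylsilylene of 21 (silicon bridging O3 and O9) | C1/C=C\[C@]2(C)CC[C@@H](C(C)C)[C@H]3O[C@H]3[C@@]1(C)O[Si](C(C)C)(C(C)C)O2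
F0 | step 12 | none | none
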